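The pyranone (ring C) of the flavanone half is disconnected at C4–C4a. Ring A is a symmetric phloroglucinol triether, so in the open precursor the future C4a and C8 are interchangeable and each lies ortho or para to all three oxygens. An activated 3-aryl-3-aryloxypropanoic acid therefore acylates this ring and closes ring C in one operation. The C2–O1 stereocentre, set earlier as a plain aryl ether by iridium-catalysed allylic etherification, is a spectator. Precursor 21 is the (S)-acid bearing a 3,5-bis(benzyloxy)phenoxy group, tetrabenzylated luteolin at C5' of ring B, and two benzyl carbonates on the ring B catechol. These disfavour benzylic ionisation and leave with the benzyl ethers in one neutral hydrogenolysis.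

Key step: step 15

Remarks and assumptions (one line each)
- The C5'–C6'' biaryl axis has three ortho oxygen substituents and no descriptor in the target, so it is treated as configurationally labile; crowded protected intermediates may appear as slowly interconverting rotamers that converge on deprotection.
- The (Sa,Sc,Sc) ligand is assigned to the (S)-ether by analogy with simple cinnamyl carbonates; both antipodes are commercial, so the sense is to be confirmed on the first batch and the mirror-image ligand taken if needed.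
- Compounds 5 and 10 are taken as catalogue chemicals.
- Benzyl carbonates are chosen over simple acyl esters on ring B: they withdraw electrons comparably, but their removal needs neither acid nor base on the free flavanone.
- Abbreviations: Bn = benzyl; TBS = tert-butyldimethylsilyl; Cbz = benzyloxycarbonyl; LutBn4 = 5,7-bis(benzyloxy)-2-[3,4-bis(benzyloxy)phenyl]-4-oxo-4H-chromen-6-yl.

Step 1
Reactants: 1 luteolin
Product: 2 7,3',4'-tri-O-benzylluteolin (5-OH free)
Conditions: BnBr (3.3 equiv), K2CO3, DMF, rt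
Reagents that add atoms: benzyl bromide, BrCc1ccccc1
Why: Williamson etherification alkylates the phenols at C7, C3' and C4' at room temperature, whereas the 5-OH is hydrogen-bonded to the C4 carbonyl and reacts only on heating.

Step 2
Reactants: 2 7,3',4'-tri-O-benzylluteolin
Product: 3 7,3',4'-tri-O-benzyl-6-iodoluteolin
Conditions: BnMe3N[ICl2] (1.05 equiv), CaCO3, CH2Cl2–MeOH, rt
Reagents that add atoms: benzyltrimethylammonium dichloroiodate, C[N+](C)(C)Cc1ccccc1.Cl[I-]Cl
Why: Electrophilic aromatic iodination of 5-hydroxy-7-alkoxyflavones with this mild iodine monochloride carrier is known to go to C6, ortho to the free phenol, while CaCO3 takes up the HCl.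

Step 3
Reactants: 3 7,3',4'-tri-O-benzyl-6-iodoluteolin
Product: 4 5,7,3',4'-tetra-O-benzyl-6-iodoluteolin
Conditions: BnBr (1.5 equiv), Cs2CO3, DMF, 50 °C
Reagents that add atoms: benzyl bromide, BrCc1ccccc1
Why: Williamson etherification under more forcing conditions overcomes the chelation of the 5-OH, and the aryl iodide is inert to carbonate base.

Step 4
Reactants: 5 3-bromo-4,5-dihydroxybenzaldehyde
Product: 6 3-bromo-4,5-bis(tert-butyldimethylsilyloxy)benzaldehyde
Conditions: TBSCl (2.5 equiv), imidazole, DMF, rt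
Reagents that add atoms: tert-butyldimethylsilyl chloride, CC(C)(C)[Si](C)(C)Cl
Why: Standard imidazole-promoted silylation masks the catechol with groups that tolerate ylide, hydride, aryloxide, borane and palladium chemistry and can later be removed by fluoride without touching benzyl ethers.

Step 5
Reactants: 6 3-bromo-4,5-bis(tert-butyldimethylsilyloxy)benzaldehyde
Product: 7 ethyl (E)-3-[3-bromo-4,5-bis(tert-butyldimethylsilyloxy)phenyl]prop-2-enoate
Conditions: Ph3P=CHCO2Et, toluene, 60 °C
Reagents that add atoms: (ethoxycarbonylmethylene)triphenylphosphorane, CCOC(=O)C=P(c1ccccc1)(c1ccccc1)c1ccccc1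
Why: Wittig olefination with a stabilised ylide needs no external base, so the aryl silyl ethers are safe, and it gives the E-cinnamate.

Step 6
Reactants: 7 ethyl (E)-cinnamate
Product: 8 (E)-3-[3-bromo-4,5-bis(tert-butyldimethylsilyloxy)phenyl]prop-2-en-1-ol
Conditions: i-Bu2AlH (2.3 equiv), CH2Cl2, −78 °C; aqueous potassium sodium tartrate
Reagents that add atoms: none
Why: 1,2-Reduction of the conjugated ester with i-Bu2AlH gives the E-allylic alcohol, and it is run before the hydride-sensitive flavone pyranone enters the molecule.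

Step 7
Reactants: 8 (E)-cinnamyl alcohol
Product: 9 (E)-3-[3-bromo-4,5-bis(tert-butyldimethylsilyloxy)phenyl]prop-2-en-1-yl methyl carbonate
Conditions: ClCO2Me, pyridine, CH2Cl2, 0 °C
Reagents that add atoms: methyl chloroformate, COC(=O)Cl
Why: O-Acylation with a chloroformate gives the linear allylic carbonate, the standard electrophile for iridium-catalysed allylic substitution, and no zerovalent palladium that could ionise it is used until it has been consumed.

Step 8
Reactants: 9 (E)-cinnamyl methyl carbonate; 10 3,5-bis(benzyloxy)phenol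
Product: 12 (S)-1-{1-[3,5-bis(benzyloxy)phenoxy]prop-2-en-1-yl}-3-bromo-4,5-bis(tert-butyldimethylsilyloxy)benzene, via lithium aryloxide 11 (not isolated)
Conditions: 10 (1.6 equiv), n-BuLi (1.5 equiv), THF, 0 °C; then 9, [Ir(cod)Cl]2 (2 mol %), (Sa,Sc,Sc)-O,O'-(1,1'-binaphthalene-2,2'-diyl) N,N-bis(1-phenylethyl)phosphoramidite (4 mol %, pre-activated with n-PrNH2), THF, rt
Reagents that add atoms: none
Why: In this iridium-catalysed asymmetric allylic etherification the cyclometalated iridium–phosphoramidite complex ionises the carbonate to an η3-allyl complex and the aryloxide attacks the aryl-substituted terminus anti to the metal, so the ligand configuration fixes the branched (S)-ether stereocentre that becomes C2.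

Step 9
Reactants: 12 (S)-branched allylic aryl ether
Product: 14 (S)-3-[3,5-bis(benzyloxy)phenoxy]-3-[3-bromo-4,5-bis(tert-butyldimethylsilyloxy)phenyl]propan-1-ol, via B-alkyl-9-BBN adduct 13 (not isolated)
Conditions: 9-BBN-H (1.5 equiv), THF, 0 °C to rt; then 30% H2O2, pH 7 phosphate buffer, 0 °C to rt
Reagents that add atoms: hydrogen peroxide, OO
Why: In this hydroboration–oxidation the bulky borane places boron on the terminal carbon only, so no β-alkoxyborane that could eliminate is formed, the buffered peroxide spares the aryl silyl ethers, and the stereocentre is not touched.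

Step 10
Reactants: 14 (S)-bromo alcohol
Product: 15 (S)-3-[3,5-bis(benzyloxy)phenoxy]-3-[3,4-bis(tert-butyldimethylsilyloxy)-5-(4,4,5,5-tetramethyl-1,3,2-dioxaborolan-2-yl)phenyl]propan-1-ol
Conditions: B2pin2 (1.3 equiv), Pd(dppf)Cl2 (5 mol %), KOAc, 1,4-dioxane, 85 °C
Reagents that add atoms: bis(pinacolato)diboron, CC1(C)OB(OC1(C)C)B1OC(C)(C)C(C)(C)O1
Why: Miyaura borylation converts the aryl bromide into the pinacol boronate under the weak base KOAc, which tolerates the free alcohol, the silyl ethers and the benzylic ether, and it comes after step 9 because peroxide would oxidise an aryl boronate.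

Step 11
Reactants: 15 (S)-ring B boronate; 4 5,7,3',4'-tetra-O-benzyl-6-iodoluteolin
Product: 16 (S)-3-[3,5-bis(benzyloxy)phenoxy]-3-[3-(LutBn4)-4,5-bis(tert-butyldimethylsilyloxy)phenyl]propan-1-ol
Conditions: Pd(OAc)2 (5 mol %), SPhos (10 mol %), K3PO4, toluene–H2O (10:1), 80 °C
Reagents that add atoms: none
Why: In this Suzuki–Miyaura coupling the hindered 2,6-dialkoxyaryl iodide is the electrophile and the ring B boronate, less hindered and less prone to protodeboronation, is the nucleophile, a pairing with precedent for 6-arylflavones; SPhos copes with three ortho substituents, and the alcohol oxidation level rules out base-induced loss of the aryloxide.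

Step 12
Reactants: 16 (S)-biaryl alcohol
Product: 18 (S)-3-[3,5-bis(benzyloxy)phenoxy]-3-[3-(LutBn4)-4,5-bis(tert-butyldimethylsilyloxy)phenyl]propanoic acid, via aldehyde 17 (not isolated)
Conditions: (n-Pr)4N[RuO4] (10 mol %), N-methylmorpholine N-oxide monohydrate (10 equiv), MeCN–CH2Cl2, rt
Reagents that add atoms: water (from the N-oxide monohydrate), O
Why: In this Ley–Griffith oxidation run with the N-oxide monohydrate, aldehyde 17 is hydrated in situ and oxidised on to the acid under nearly neutral conditions, which avoids β-elimination of the aryloxide and any halogenating or strongly acidic oxidant that would attack the phloroglucinol ring.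

Step 13
Reactants: 18 (S)-bis-silylated acid
Product: 19 (S)-3-[3,5-bis(benzyloxy)phenoxy]-3-[3-(LutBn4)-4,5-dihydroxyphenyl]propanoic acid
Conditions: n-Bu4NF (2.5 equiv), AcOH (3 equiv), THF, 0 °C, argon; extractive work-up at pH 4, used directly
Reagents that add atoms: none
Why: Fluoride-induced cleavage of aryl silyl ethers is fast at 0 °C, the acetic acid buffer keeps the medium close to neutral, and a carboxylic acid or carboxylate is not prone to E1cB loss of the β-aryloxide.

Step 14
Reactants: 19 (S)-catechol acid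
Product: 21 (S)-3-[3,5-bis(benzyloxy)phenoxy]-3-[3-(LutBn4)-4,5-bis(benzyloxycarbonyloxy)phenyl]propanoic acid, via mixed carbonic anhydride 20 (not isolated)
Conditions: CbzCl (4 equiv), pyridine, CH2Cl2, 0 °C; then H2O–THF, rt
Reagents that add atoms: benzyl chloroformate, O=C(Cl)OCc1ccccc1; water, O
Why: O-Acylation with a chloroformate, the classical carbonate protection of phenol carboxylic acids, converts both phenols into benzyl carbonates, and the carboxyl group is acylated too but the far more reactive mixed anhydride 20 is hydrolysed back to the acid by the aqueous pyridine quench.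

Step 15
Reactants: 21 (S)-bis(benzyl carbonate) acid
Product: 23 (2S)-5,7-bis(benzyloxy)-2-[3-(LutBn4)-4,5-bis(benzyloxycarbonyloxy)phenyl]chroman-4-one, via acyl trifluoroacetate 22 (not isolated)
Conditions: (CF3CO)2O (1.3 equiv), CH2Cl2 (0.01 M), −30 to 0 °C; cold aqueous NaHCO3
Reagents that add atoms: none
Why: Trifluoroacetic anhydride turns the acid into acyl trifluoroacetate 22, whose acyl carbon is attacked by the ring A carbon ortho to the ether oxygen; the arenium ion loses its proton and trifluoroacetate leaves, which creates C4–C4a. The closest known reaction type is the intramolecular Friedel–Crafts acylation of 3-aryloxy- and 3-aryl-3-aryloxypropanoic acids to chroman-4-ones and 2-arylchroman-4-ones, which needs no Lewis acid when the arene is a phloroglucinol ether. The only ring formed, six-membered ring C, closes in the 6-exo-trig mode with the carbonyl oxygen outside the ring. No stereocentre is created and C2 takes no part in bond making or breaking, so its S configuration is retained as long as C2–O1 neither ionises nor is lost by β-elimination: the carbonate at O4' (para to the benzylic carbon) and the one at O3' raise the barrier to the benzylic cation, and the absence of base and the low temperature disfavour elimination. Site selectivity rests on the substrate, because the two reachable ortho carbons are equivalent, the carbon between the two benzyloxy groups cannot reach the acyl carbon, and every other arene is less nucleophilic and available only intermolecularly at high dilution. A near-stoichiometric amount of anhydride limits C-trifluoroacetylation of ring A before closure, and the aryl ketone formed deactivates the ring afterwards.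

Step 16
Reactants: 23 protected biflavonoid
Product: 24 (2S)-2-{3-[2-(3,4-dihydroxyphenyl)-5,7-dihydroxy-4-oxo-4H-chromen-6-yl]-4,5-dihydroxyphenyl}-5,7-dihydroxychroman-4-one (CNP0333260.1)
Conditions: H2 (1 atm), 10% Pd/C, THF–EtOH, rt; filtration, evaporation
Reagents that add atoms: none
Why: Catalytic hydrogenolysis cleaves the six benzyl ethers and the two benzyl carbonates (which then lose CO2) under neutral conditions, so the free flavanone never meets acid or base that could open ring C and racemise C2, while the flavone C2''=C3'' bond and the aryl ketone react far more slowly and the reaction is stopped once debenzylation is complete.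

Compound list
1 | luteolin | O=c1cc(-c2ccc(O)c(O)c2)oc2cc(O)cc(O)c12 | starting material
2 | 7,3',4'-tri-O-benzylluteolin | O=c1cc(-c2ccc(OCc3ccccc3)c(OCc3ccccc3)c2)oc2cc(OCc3ccccc3)cc(O)c12 | intermediate
3 | 7,3',4'-tri-O-benzyl-6-iodoluteolin | O=c1cc(-c2ccc(OCc3ccccc3)c(OCc3ccccc3)c2)oc2cc(OCc3ccccc3)c(I)c(O)c12 | intermediate
4 | 5,7,3',4'-tetra-O-benzyl-6-iodoluteolin | O=c1cc(-c2ccc(OCc3ccccc3)c(OCc3ccccc3)c2)oc2cc(OCc3ccccc3)c(I)c(OCc3ccccc3)c12 | intermediate
5 | 3-bromo-4,5-dihydroxybenzaldehyde | O=Cc1cc(O)c(O)c(Br)c1 | starting material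
6 | 3-bromo-4,5-bis(tert-butyldimethylsilyloxy)benzaldehyde | O=Cc1cc(O[Si](C)(C)C(C)(C)C)c(O[Si](C)(C)C(C)(C)C)c(Br)c1 | intermediate
7 | ethyl (E)-3-[3-bromo-4,5-bis(TBSO)phenyl]prop-2-enoate | CCOC(=O)/C=C/c1cc(O[Si](C)(C)C(C)(C)C)c(O[Si](C)(C)C(C)(C)C)c(Br)c1 | intermediate
8 | (E)-3-[3-bromo-4,5-bis(TBSO)phenyl]prop-2-en-1-ol | OC/C=C/c1cc(O[Si](C)(C)C(C)(C)C)c(O[Si](C)(C)C(C)(C)C)c(Br)c1 | intermediate
9 | (E)-3-[3-bromo-4,5-bis(TBSO)phenyl]prop-2-en-1-yl methyl carbonate | COC(=O)OC/C=C/c1cc(O[Si](C)(C)C(C)(C)C)c(O[Si](C)(C)C(C)(C)C)c(Br)c1 | intermediate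
10 | 3,5-bis(benzyloxy)phenol | Oc1cc(OCc2ccccc2)cc(OCc2ccccc2)c1 | starting material
11 | lithium 3,5-bis(benzyloxy)phenoxide (formed in the flask) | [Li+].[O-]c1cc(OCc2ccccc2)cc(OCc2ccccc2)c1 | intermediate
12 | (S)-branched allylic aryl ether | C=C[C@@H](c1cc(O[Si](C)(C)C(C)(C)C)c(O[Si](C)(C)C(C)(C)C)c(Br)c1)Oc1cc(OCc2ccccc2)cc(OCc2ccccc2)c1 | intermediate
13 | (S)-B-alkyl-9-borabicyclo[3.3.1]nonane adduct (formed in the flask) | B1(CC[C@@H](c2cc(O[Si](C)(C)C(C)(C)C)c(O[Si](C)(C)C(C)(C)C)c(Br)c2)Oc2cc(OCc3ccccc3)cc(OCc3ccccc3)c2)C2CCCC1CCC2 | intermediate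
14 | (S)-3-[3,5-bis(benzyloxy)phenoxy]-3-[3-bromo-4,5-bis(TBSO)phenyl]propan-1-ol | OCC[C@@H](c1cc(O[Si](C)(C)C(C)(C)C)c(O[Si](C)(C)C(C)(C)C)c(Br)c1)Oc1cc(OCc2ccccc2)cc(OCc2ccccc2)c1 | intermediate
15 | (S)-ring B pinacol boronate alcohol | OCC[C@@H](c1cc(O[Si](C)(C)C(C)(C)C)c(O[Si](C)(C)C(C)(C)C)c(B2OC(C)(C)C(C)(C)O2)c1)Oc1cc(OCc2ccccc2)cc(OCc2ccccc2)c1 | intermediate
16 | (S)-biaryl alcohol (bis-TBS, LutBn4) | OCC[C@@H](c1cc(O[Si](C)(C)C(C)(C)C)c(O[Si](C)(C)C(C)(C)C)c(-c2c(OCc3ccccc3)cc3oc(-c4ccc(OCc5ccccc5)c(OCc5ccccc5)c4)cc(=O)c3c2OCc2ccccc2)c1)Oc1cc(OCc2ccccc2)cc(OCc2ccccc2)c1 | intermediate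
17 | (S)-biaryl aldehyde (formed in the flask) | O=CC[C@@H](c1cc(O[Si](C)(C)C(C)(C)C)c(O[Si](C)(C)C(C)(C)C)c(-c2c(OCc3ccccc3)cc3oc(-c4ccc(OCc5ccccc5)c(OCc5ccccc5)c4)cc(=O)c3c2OCc2ccccc2)c1)Oc1cc(OCc2ccccc2)cc(OCc2ccccc2)c1 | intermediate
18 | (S)-biaryl acid (bis-TBS) | OC(=O)C[C@@H](c1cc(O[Si](C)(C)C(C)(C)C)c(O[Si](C)(C)C(C)(C)C)c(-c2c(OCc3ccccc3)cc3oc(-c4ccc(OCc5ccccc5)c(OCc5ccccc5)c4)cc(=O)c3c2OCc2ccccc2)c1)Oc1cc(OCc2ccccc2)cc(OCc2ccccc2)c1 | intermediate
19 | (S)-biaryl catechol acid | OC(=O)C[C@@H](c1cc(O)c(O)c(-c2c(OCc3ccccc3)cc3oc(-c4ccc(OCc5ccccc5)c(OCc5ccccc5)c4)cc(=O)c3c2OCc2ccccc2)c1)Oc1cc(OCc2ccccc2)cc(OCc2ccccc2)c1 | intermediate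
20 | (S)-mixed carboxylic–benzyl carbonic anhydride, bis(benzyl carbonate) (formed in the flask) | O=C(OCc1ccccc1)OC(=O)C[C@@H](c1cc(OC(=O)OCc2ccccc2)c(OC(=O)OCc2ccccc2)c(-c2c(OCc3ccccc3)cc3oc(-c4ccc(OCc5ccccc5)c(OCc5ccccc5)c4)cc(=O)c3c2OCc2ccccc2)c1)Oc1cc(OCc2ccccc2)cc(OCc2ccccc2)c1 | intermediate
21 | (S)-3-[3,5-bis(benzyloxy)phenoxy]-3-[3-(LutBn4)-4,5-bis(benzyloxycarbonyloxy)phenyl]propanoic acid (key-step precursor) | OC(=O)C[C@@H](c1cc(OC(=O)OCc2ccccc2)c(OC(=O)OCc2ccccc2)c(-c2c(OCc3ccccc3)cc3oc(-c4ccc(OCc5ccccc5)c(OCc5ccccc5)c4)cc(=O)c3c2OCc2ccccc2)c1)Oc1cc(OCc2ccccc2)cc(OCc2ccccc2)c1 | intermediate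
22 | (S)-acyl trifluoroacetate (formed in the flask) | O=C(OC(=O)C(F)(F)F)C[C@@H](c1cc(OC(=O)OCc2ccccc2)c(OC(=O)OCc2ccccc2)c(-c2c(OCc3ccccc3)cc3oc(-c4ccc(OCc5ccccc5)c(OCc5ccccc5)c4)cc(=O)c3c2OCc2ccccc2)c1)Oc1cc(OCc2ccccc2)cc(OCc2ccccc2)c1 | intermediate
23 | (2S)-protected target: hexabenzyl ether, ring B bis(benzyl carbonate) (key-step product) | O=C1C[C@@H](c2cc(OC(=O)OCc3ccccc3)c(OC(=O)OCc3ccccc3)c(-c3c(OCc4ccccc4)cc4oc(-c5ccc(OCc6ccccc6)c(OCc6ccccc6)c5)cc(=O)c4c3OCc3ccccc3)c2)Oc2cc(OCc3ccccc3)cc(OCc3ccccc3)c21 | intermediate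
24 | CNP0333260.1, (2S)-5'-(luteolin-6-yl)eriodictyol | O=C1C[C@@H](c2cc(O)c(O)c(-c3c(O)cc4oc(-c5ccc(O)c(O)c5)cc(=O)c4c3O)c2)Oc2cc(O)cc(O)c21 | target

Total step count: 16. Longest linear sequence: 13 steps (5 to 24, steps 4–16); the luteolin branch (steps 1–3) joins at step 11.

Steps most likely to fail

1. Step 15 (key step).
- What may go wrong: acid-induced heterolysis of the benzylic C2–O1 bond, or β-elimination of the aryloxide from the activated acyl compound, either of which erodes enantiopurity or destroys the ether. Competing C-trifluoroacetylation of ring A and acid-promoted benzyl migration are further risks.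
- Fallback: the same bond is closed from a tertiary amide by a pyridine-buffered intramolecular Vilsmeier–Haack-type acylation, so no free Brønsted acid builds up. It sets out from 18. Coupling with dimethylamine hydrochloride (EDC·HCl, HOBt, i-Pr2NEt, CH2Cl2) should give the bis-silylated N,N-dimethylamide F1. n-Bu4NF/AcOH then gives the catechol amide F2, and CbzCl/pyridine gives the bis(benzyl carbonate) amide F3, where no carboxyl group interferes. Tf2O and 2-fluoropyridine (CH2Cl2, −78 to 0 °C) activate the amide, ring A attacks the activated carbon, and the cyclic C4 iminium triflate F4 is hydrolysed with pH 7 buffer. The fallback comes back to the route at 23.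

2. Step 11.
- What may go wrong: slow transmetalation and reductive elimination around the crowded axis, protodeboronation of the boronate, hydrodeiodination of the iodide, and loss of aryl silyl groups in hot aqueous base.
- Fallback: a role-reversed Negishi coupling that is anhydrous and free of base and skips step 10. It sets out from 4 and 14. LiCl-assisted insertion of zinc dust into iodide 4 (THF, 25–50 °C) should give the flavon-6-ylzinc iodide F5, a strong nucleophile that tolerates the pyranone. F5 is added slowly to bromide 14 with Pd(OAc)2/SPhos in THF at 25–50 °C, conditions known to tolerate free hydroxyl groups. The fallback comes back to the route at 16.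

3. Step 8.
- What may go wrong: silyl transfer from the catechol to the aryloxide or to liberated methoxide, C-allylation of the ambident electron-rich aryloxide, and erosion of regio- or enantioselectivity through reversible ionisation of the product ether.
- Fallback: the stereocentre is set by reagent-controlled carbonyl allylation and the ether is made by invertive substitution. It sets out from 6. Brown allylation with B-allyldiisopinocampheylborane derived from (−)-α-pinene (Et2O, −78 °C, ethanolamine work-up) should give the (R)-homoallylic alcohol F6. Mitsunobu reaction with 10 (PPh3, DIAD, toluene, 0 °C) inverts the centre to the (S)-homoallylic aryl ether F7. Lemieux–Johnson cleavage (OsO4 cat., NaIO4, 2,6-lutidine, dioxane–H2O) gives the (S)-β-aryloxy aldehyde F8, and NaBH4 (THF–MeOH, 0 °C) reduces it. The fallback comes back to the route at 14.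

Further compounds
F1 | step 15 | (S)-bis-silylated N,N-dimethylamide | CN(C)C(=O)C[C@@H](c1cc(O[Si](C)(C)C(C)(C)C)c(O[Si](C)(C)C(C)(C)C)c(-c2c(OCc3ccccc3)cc3oc(-c4ccc(OCc5ccccc5)c(OCc5ccccc5)c4)cc(=O)c3c2OCc2ccccc2)c1)Oc1cc(OCc2ccccc2)cc(OCc2ccccc2)c1
F2 | step 15 | (S)-catechol N,N-dimethylamide | CN(C)C(=O)C[C@@H](c1cc(O)c(O)c(-c2c(OCc3ccccc3)cc3oc(-c4ccc(OCc5ccccc5)c(OCc5ccccc5)c4)cc(=O)c3c2OCc2ccccc2)c1)Oc1cc(OCc2ccccc2)cc(OCc2ccccc2)c1
F3 | step 15 | (S)-bis(benzyl carbonate) N,N-dimethylamide | CN(C)C(=O)C[C@@H](c1cc(OC(=O)OCc2ccccc2)c(OC(=O)OCc2ccccc2)c(-c2c(OCc3ccccc3)cc3oc(-c4ccc(OCc5ccccc5)c(OCc5ccccc5)c4)cc(=O)c3c2OCc2ccccc2)c1)Oc1cc(OCc2ccccc2)cc(OCc2ccccc2)c1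
F4 | step 15 | (2S)-cyclic C4 N,N-dimethyliminium triflate | C[N+](C)=C1C[C@@H](c2cc(OC(=O)OCc3ccccc3)c(OC(=O)OCc3ccccc3)c(-c3c(OCc4ccccc4)cc4oc(-c5ccc(OCc6ccccc6)c(OCc6ccccc6)c5)cc(=O)c4c3OCc3ccccc3)c2)Oc2cc(OCc3ccccc3)cc(OCc3ccccc3)c21.[O-]S(=O)(=O)C(F)(F)F
F5 | step 11 | 5,7,3',4'-tetra-O-benzylluteolin-6-ylzinc iodide | O=c1cc(-c2ccc(OCc3ccccc3)c(OCc3ccccc3)c2)oc2cc(OCc3ccccc3)c([Zn]I)c(OCc3ccccc3)c12
F6 | step 8 | (R)-1-[3-bromo-4,5-bis(TBSO)phenyl]but-3-en-1-ol | C=CC[C@H](c1cc(O[Si](C)(C)C(C)(C)C)c(O[Si](C)(C)C(C)(C)C)c(Br)c1)O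
F7 | step 8 | (S)-homoallylic 3,5-bis(benzyloxy)phenyl ether | C=CC[C@@H](c1cc(O[Si](C)(C)C(C)(C)C)c(O[Si](C)(C)C(C)(C)C)c(Br)c1)Oc1cc(OCc2ccccc2)cc(OCc2ccccc2)c1
F8 | step 8 | (S)-3-[3,5-bis(benzyloxy)phenoxy]-3-[3-bromo-4,5-bis(TBSO)phenyl]propanal | O=CC[C@@H](c1cc(O[Si](C)(C)C(C)(C)C)c(O[Si](C)(C)C(C)(C)C)c(Br)c1)Oc1cc(OCc2ccccc2)cc(OCc2ccccc2)c1
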